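**Plan**
1. Ring numbering used throughout: C1 = quaternary carbinol carbon (bears CH2OBz), C2=C3, C4 = benzoate carbon, C5 and C6 = diol carbons. Retrosynthetic cuts, in order: the Si–O bonds of a disiloxane bridge on O5/O6; the ester C–O bond at the exocyclic CH2 (benzoate opening of a spiro-oxirane); the C1–CH2 bond (cyclohexenone + sulfonium methylide); the C1–C2 ring bond and the C2=C3 alkene (Ferrier carbocyclization and dehydration of a D-glucose hex-5-enopyranoside).
2. Forward: methyl α-D-glucopyranoside → O2 benzoate → 6-iodide → O3/O4 disiloxane → 5-ene → cyclohexanone (the carbocycle, closed by aldol) → enone → spiro-oxirane (temporary second ring) → primary benzoate → desilylation.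
3. Stereochemistry: C2, C3, C4 of D-glucose become C4, C5, C6 unchanged, and the O2 benzoate of step 1 is the C4 benzoate of the target. C1 is the only new centre and is set by substrate control in the key step.
4. Enabling feature: C1 lies between the C2=C3 alkene and oxygenated C6, so it is a masked enone carbonyl. With O4, O5, O6 equatorial, its CH2 is axial (cis to O6) and its OH equatorial (trans to O6), which is what axial attack of a one-carbon nucleophile on the half-chair enone delivers.
5. Helpers: the ketone oxidation level at C1; a seven-membered disiloxane ring across the trans O5/O6 pair (locks the all-equatorial half-chair, removed in step 9); the oxirane (brings in CH2 and the tertiary OH together and is opened by benzoate in step 8, so neither hydroxyl needs protection).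

Key step: step 7

Remark: the target is the (1R,4S,5S,6S) isomer in the numbering above. Ketone 6 is drawn as its expected major epimer at the new carbinol carbon; the minor epimer gives the same enone.

**Step 1**
Reactants: 1 methyl α-D-glucopyranoside
Product: 2 methyl 2-O-benzoyl-α-D-glucopyranoside
Conditions: BzCl (1.1 equiv), Me2SnCl2 (5 mol %), i-Pr2NEt, THF, rt
Reagents that add atoms: benzoyl chloride, O=C(Cl)c1ccccc1
Why: Organotin-catalysed regioselective acylation, in which Me2SnCl2 chelates the 1,2-cis O1/O2 pair of the α-glucoside and activates the equatorial O2, so one equivalent of benzoyl chloride should acylate O2 in preference to O6, O3 and O4 without touching any stereocentre.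

**Step 2**
Reactants: 2 methyl 2-O-benzoyl-α-D-glucopyranoside
Product: 3 methyl 2-O-benzoyl-6-deoxy-6-iodo-α-D-glucopyranoside
Conditions: PPh3, I2, imidazole, THF, 60 °C
Reagents that add atoms: iodine, II
Why: Garegg–Samuelsson (Appel-type) iodination, in which the least hindered primary O6 is activated as an alkoxyphosphonium ion and displaced by iodide in an SN2 step while the secondary 3,4-diol and the benzoate stay untouched.

**Step 3**
Reactants: 3 methyl 2-O-benzoyl-6-deoxy-6-iodo-α-D-glucopyranoside
Product: 4 methyl 2-O-benzoyl-6-deoxy-6-iodo-3,4-O-(1,1,3,3-tetraisopropyldisiloxane-1,3-diyl)-α-D-glucopyranoside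
Conditions: (i-Pr2SiCl)2O, imidazole, DMF, 0 °C → rt
Reagents that add atoms: 1,3-dichloro-1,1,3,3-tetraisopropyldisiloxane, CC(C)[Si](Cl)(C(C)C)O[Si](Cl)(C(C)C)C(C)C
Why: Silyl ether formation with a bifunctional chlorosilane, where the only free hydroxyls are the trans-diequatorial O3/O4 pair, which the disiloxane should bridge as a seven-membered ring as is known for vicinal trans-diols of cyclohexane polyols, under conditions too mild for benzoyl migration.

**Step 4**
Reactants: 4 methyl 2-O-benzoyl-6-deoxy-6-iodo-3,4-O-(1,1,3,3-tetraisopropyldisiloxane-1,3-diyl)-α-D-glucopyranoside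
Product: 5 methyl 2-O-benzoyl-6-deoxy-3,4-O-(1,1,3,3-tetraisopropyldisiloxane-1,3-diyl)-α-D-xylo-hex-5-enopyranoside
Conditions: DBU, DMF, 80 °C
Reagents that add atoms: none
Why: E2 dehydrohalogenation of a 6-deoxy-6-iodopyranoside with an amidine base, the standard entry to hex-5-enopyranosides, in which H5 is the only β-hydrogen so the exocyclic enol ether is the only possible alkene and the C5 centre is given up on purpose.

**Step 5**
Reactants: 5 methyl 2-O-benzoyl-6-deoxy-3,4-O-(1,1,3,3-tetraisopropyldisiloxane-1,3-diyl)-α-D-xylo-hex-5-enopyranoside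
Product: 6 (2S,3R,4S,5S)-4-(benzoyloxy)-5-hydroxy-2,3-[(1,1,3,3-tetraisopropyldisiloxane-1,3-diyl)bis(oxy)]cyclohexan-1-one
Conditions: Hg(OCOCF3)2 (10 mol %), acetone/H2O 2:1, rt
Reagents that add atoms: water, O
Why: Ferrier carbocyclization, in which catalytic hydroxymercuration of the enol ether gives a hemiketal that loses methanol to a C6-mercurated 5-keto-aldehyde, and this closes by intramolecular aldol reaction (6-(enolendo)-exo-trig) with the three sugar centres untouched, the new carbinol centre arising mainly cis to the neighbouring benzoate and being removed in step 6.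

**Step 6**
Reactants: 6 (2S,3R,4S,5S)-4-(benzoyloxy)-5-hydroxy-2,3-[(1,1,3,3-tetraisopropyldisiloxane-1,3-diyl)bis(oxy)]cyclohexan-1-one
Product: 8 (4S,5R,6S)-4-(benzoyloxy)-5,6-[(1,1,3,3-tetraisopropyldisiloxane-1,3-diyl)bis(oxy)]cyclohex-2-en-1-one, via mesylate 7 (not isolated)
Conditions: MsCl, Et3N, CH2Cl2, 0 °C → rt
Reagents that add atoms: none
Why: Mesylation of the β-hydroxyl followed by E1cB elimination under the same conditions (dehydration of an aldol) should give the conjugated enone from either epimer of 6, while the α-centre C6 stays in its equatorial, thermodynamically preferred configuration enforced by the bridge.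

**Step 7**
Reactants: 8 (4S,5R,6S)-4-(benzoyloxy)-5,6-[(1,1,3,3-tetraisopropyldisiloxane-1,3-diyl)bis(oxy)]cyclohex-2-en-1-one; 9 trimethylsulfonium iodide
Product: 11 (3R,6S,7R,8S)-6-(benzoyloxy)-7,8-[(1,1,3,3-tetraisopropyldisiloxane-1,3-diyl)bis(oxy)]-1-oxaspiro[2.5]oct-4-ene, via sulfonium betaine 10 (not isolated)
Conditions: Me3S+ I− (1.5 equiv), KN(SiMe3)2 (1.4 equiv), THF, −10 °C; then 8, −40 → 0 °C
Reagents that add atoms: trimethylsulfonium iodide, C[S+](C)C.[I-]
Why: Corey–Chaykovsky epoxidation, in which the methylide carbon adds irreversibly to the C1 carbonyl to give betaine 10 and the alkoxide then displaces dimethyl sulfide. The oxirane is the only ring closed, in the 3-exo-tet mode. The closest known reaction type is the epoxidation of cyclohexanones and cyclohexenones with dimethylsulfonium methylide, which places the new C–C bond axial under kinetic control. C1 is controlled through the ring by the existing centres: the trans-fused disiloxane holds O5 and O6 (and with them O4) equatorial, so axial attack comes from the face anti to the axial C6–H, the CH2 ends cis to O6 and the oxirane oxygen equatorial and trans to O6, as the target requires. The step needs 1,2- over 1,4-addition (secured by using the sulfonium and not the sulfoxonium ylide), ketone over benzoate attack (the ketone is far more electrophilic at low temperature and no excess amide base is present) and no enolisation towards C6 with β-elimination of O5 (the equatorial C5–O bond held by the bridge cannot align with the enolate π system).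

**Step 8**
Reactants: 11 (3R,6S,7R,8S)-6-(benzoyloxy)-7,8-[(1,1,3,3-tetraisopropyldisiloxane-1,3-diyl)bis(oxy)]-1-oxaspiro[2.5]oct-4-ene
Product: 12 [(1R,4S,5R,6S)-4-(benzoyloxy)-1-hydroxy-5,6-[(1,1,3,3-tetraisopropyldisiloxane-1,3-diyl)bis(oxy)]cyclohex-2-en-1-yl]methyl benzoate
Conditions: PhCO2H (2 equiv), n-Bu4N+ PhCO2− (20 mol %), toluene, 70 °C
Reagents that add atoms: benzoic acid, O=C(O)c1ccccc1
Why: Nucleophilic ring opening of a 2,2-disubstituted oxirane by carboxylate (SN2 at the unhindered CH2 with benzoic acid as proton source), an addition in which the C1–O bond is not broken, so the C1 configuration is kept and the tertiary hydroxyl is set free without ever having been protected.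

**Step 9**
Reactants: 12 [(1R,4S,5R,6S)-4-(benzoyloxy)-1-hydroxy-5,6-[(1,1,3,3-tetraisopropyldisiloxane-1,3-diyl)bis(oxy)]cyclohex-2-en-1-yl]methyl benzoate
Product: 13 Kweichowenol B, [(1R,4S,5S,6S)-4-(benzoyloxy)-1,5,6-trihydroxycyclohex-2-en-1-yl]methyl benzoate
Conditions: HF·pyridine, pyridine/THF, 0 °C → rt
Reagents that add atoms: none
Why: Fluoride-driven cleavage of the Si–O bonds of the disiloxane (desilylation with buffered HF) under weakly acidic conditions that should neither move the benzoates onto the new 5,6-diol nor ionise the deactivated tertiary allylic alcohol.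

**Compound list**
1 | methyl α-D-glucopyranoside | CO[C@H]1O[C@H](CO)[C@@H](O)[C@H](O)[C@H]1O | starting material
2 | methyl 2-O-benzoyl-α-D-glucopyranoside | CO[C@H]1O[C@H](CO)[C@@H](O)[C@H](O)[C@H]1OC(=O)c2ccccc2 | intermediate
3 | methyl 2-O-benzoyl-6-deoxy-6-iodo-α-D-glucopyranoside | CO[C@H]1O[C@H](CI)[C@@H](O)[C@H](O)[C@H]1OC(=O)c2ccccc2 | intermediate
4 | methyl 2-O-benzoyl-6-deoxy-6-iodo-3,4-O-(1,1,3,3-tetraisopropyldisiloxane-1,3-diyl)-α-D-glucopyranoside | CO[C@H]1O[C@H](CI)[C@H]2O[Si](C(C)C)(C(C)C)O[Si](C(C)C)(C(C)C)O[C@@H]2[C@H]1OC(=O)c3ccccc3 | intermediate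
5 | methyl 2-O-benzoyl-6-deoxy-3,4-O-(1,1,3,3-tetraisopropyldisiloxane-1,3-diyl)-α-D-xylo-hex-5-enopyranoside | CO[C@H]1OC(=C)[C@H]2O[Si](C(C)C)(C(C)C)O[Si](C(C)C)(C(C)C)O[C@@H]2[C@H]1OC(=O)c3ccccc3 | intermediate
6 | (2S,3R,4S,5S)-4-(benzoyloxy)-5-hydroxy-2,3-[(1,1,3,3-tetraisopropyldisiloxane-1,3-diyl)bis(oxy)]cyclohexan-1-one | O=C1C[C@H](O)[C@H](OC(=O)c2ccccc2)[C@H]3O[Si](C(C)C)(C(C)C)O[Si](C(C)C)(C(C)C)O[C@H]13 | intermediate
7 | 5-O-methanesulfonate of ketone 6, configuration unchanged | O=C1C[C@H](OS(C)(=O)=O)[C@H](OC(=O)c2ccccc2)[C@H]3O[Si](C(C)C)(C(C)C)O[Si](C(C)C)(C(C)C)O[C@H]13 | intermediate (not isolated)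
8 | (4S,5R,6S)-4-(benzoyloxy)-5,6-[(1,1,3,3-tetraisopropyldisiloxane-1,3-diyl)bis(oxy)]cyclohex-2-en-1-one | O=C1C=C[C@H](OC(=O)c2ccccc2)[C@H]3O[Si](C(C)C)(C(C)C)O[Si](C(C)C)(C(C)C)O[C@H]13 | intermediate
9 | trimethylsulfonium iodide | C[S+](C)C.[I-] | starting material
10 | sulfonium betaine: C1 alkoxide of 8 bearing an axial CH2–S+Me2 group at C1 | C[S+](C)C[C@]1([O-])C=C[C@H](OC(=O)c2ccccc2)[C@H]3O[Si](C(C)C)(C(C)C)O[Si](C(C)C)(C(C)C)O[C@H]13 | intermediate (not isolated)
11 | (3R,6S,7R,8S)-6-(benzoyloxy)-7,8-[(1,1,3,3-tetraisopropyldisiloxane-1,3-diyl)bis(oxy)]-1-oxaspiro[2.5]oct-4-ene | C1O[C@]12C=C[C@H](OC(=O)c3ccccc3)[C@H]4O[Si](C(C)C)(C(C)C)O[Si](C(C)C)(C(C)C)O[C@H]24 | intermediate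
12 | [(1R,4S,5R,6S)-4-(benzoyloxy)-1-hydroxy-5,6-[(1,1,3,3-tetraisopropyldisiloxane-1,3-diyl)bis(oxy)]cyclohex-2-en-1-yl]methyl benzoate | O=C(OC[C@]1(O)C=C[C@H](OC(=O)c2ccccc2)[C@H]3O[Si](C(C)C)(C(C)C)O[Si](C(C)C)(C(C)C)O[C@H]13)c4ccccc4 | intermediate
13 | Kweichowenol B, [(1R,4S,5S,6S)-4-(benzoyloxy)-1,5,6-trihydroxycyclohex-2-en-1-yl]methyl benzoate | O=C(OC[C@]1(O)C=C[C@H](OC(=O)c2ccccc2)[C@@H](O)[C@@H]1O)c1ccccc1 | target

Total step count: 9. Longest linear sequence: 9 steps (1 → 13).

**Steps most likely to fail**

Step 7. The ylide addition may show poor facial selectivity (equatorial instead of axial attack), or the ylide may enolise the enone. The fallback sets out from 8 and comes back at 12; it makes the C1–CH2 bond by olefination and the tertiary C–O bond by osmylation. Wittig methylenation of 8 (Ph3P+CH3 Br−, KN(SiMe3)2, THF, −78 → 0 °C) should give the exocyclic diene F1. Dihydroxylation with OsO4 (cat.) and N-methylmorpholine N-oxide in acetone/H2O should take the 1,1-disubstituted exocyclic alkene in preference to the ring alkene deactivated by the allylic benzoate, from the equatorial direction, to give the hydroxymethyl carbinol F2 with the tertiary OH equatorial and trans to O6. Benzoylation of the primary hydroxyl (BzCl, pyridine, CH2Cl2, −20 °C) then gives 12.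

Step 8. Benzoate may attack the vinyl oxirane at the wrong carbon (SN2′ at C3 or ionisation at the tertiary allylic C1), or the silyl bridge may migrate to the new tertiary alkoxide. The fallback sets out from 11 and comes back at 13; it reverses the order of the last two operations and uses a directed opening. Desilylation of 11 with n-Bu4NF/AcOH (THF, 0 °C) should give the spiro-oxirane diol F3. Ti(OiPr)4 and PhCO2H (CH2Cl2, rt) should then bind the C6 hydroxyl of this 2,3-epoxy alcohol array and deliver benzoate to the distal CH2 carbon, giving 13 directly.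

Step 1. Regiocontrol of the monoacylation may be lost (benzoylation at the primary O6 or at O3, or over-acylation). The fallback sets out from 1 and comes back at 2; it blocks O4/O6 temporarily. Acetalisation of 1 with PhCH(OMe)2 and camphorsulfonic acid (DMF, 60 °C) should give methyl 4,6-O-[(R)-benzylidene]-α-D-glucopyranoside F4. N-Benzoylimidazole in refluxing CHCl3 should acylate the more acidic O2 to give methyl 2-O-benzoyl-4,6-O-[(R)-benzylidene]-α-D-glucopyranoside F5. Hydrolysis of the acetal (80% aqueous AcOH, 60 °C) then gives 2.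

**Further compounds**
F1 | step 7 | exocyclic diene: enone 8 with the C1 carbonyl oxygen replaced by CH2, oxygenated centres as in 8 | C=C1C=C[C@H](OC(=O)c2ccccc2)[C@H]3O[Si](C(C)C)(C(C)C)O[Si](C(C)C)(C(C)C)O[C@H]13
F2 | step 7 | hydroxymethyl carbinol: compound 12 without the primary benzoyl group | OC[C@]1(O)C=C[C@H](OC(=O)c2ccccc2)[C@H]3O[Si](C(C)C)(C(C)C)O[Si](C(C)C)(C(C)C)O[C@H]13
F3 | step 8 | spiro-oxirane diol: compound 11 without the disiloxane bridge | C1O[C@]12C=C[C@H](OC(=O)c3ccccc3)[C@@H](O)[C@@H]2O
F4 | step 1 | methyl 4,6-O-[(R)-benzylidene]-α-D-glucopyranoside | CO[C@H]1O[C@@H]2CO[C@@H](c3ccccc3)O[C@H]2[C@H](O)[C@H]1O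
F5 | step 1 | methyl 2-O-benzoyl-4,6-O-[(R)-benzylidene]-α-D-glucopyranoside | CO[C@H]1O[C@@H]2CO[C@@H](c3ccccc3)O[C@H]2[C@H](O)[C@H]1OC(=O)c4ccccc4
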